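**Retrosynthetic overview**

- Labels: dihydrobenzofuran O1, C2, C3, C3a, C4–C7, C7a (benzo ring = ring A); pendant aryl on C2 = ring B; side chain on C5 = C1'–C3'. The target is (2S,3S,1'R,2'S).
- The C1' carbinol comes last, by chelate-controlled reduction of an α-hydroxy ketone. The C5–C1' bond comes from the C5 aryllithium (from C5–Br) and the Weinreb amide of O-silyl (S)-lactic acid.
- The C3 methyl comes from a C3 ester, which is first epimerised from cis to trans.
- Feature the route rests on: C2 is a methine carrying O1 and ring B, bonded to C3, which sits on C3a ortho to O1. The O1–CH2–ring B ether C–H therefore lies 1,5 to a carbene at C3. Carbene C–H insertion forms C2–C3 and closes the O1–C2–C3–C3a–C7a ring, the only ring made (rings A and B are bought).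
- The diazoester comes from an aryl iodide (I/Mg exchange, dimethyl oxalate, tosylhydrazone). The O1–CH2 ether comes from a Mitsunobu reaction of the ring A iodophenol with the ring B benzylic alcohol.

Key step: step 7

Assumption: in the closest cases the S-ligand catalyst of this family gives the 2R cis ester, so the R-ligand catalyst is specified for 2S; if a first run shows the opposite sense, the enantiomeric catalyst is used and nothing else changes.

**Route**

Step 1
Reactants: 1 3-hydroxy-4,5-dimethoxybenzaldehyde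
Product: 2 3,4-dimethoxy-5-[(triisopropylsilyl)oxy]benzaldehyde
Conditions: TIPSCl, imidazole, DMF, rt
Reagents that add atoms: triisopropylsilyl chloride, CC(C)[Si](Cl)(C(C)C)C(C)C
Why: Imidazole-mediated silylation of the only phenol (silyl ether formation) should be clean, and the bulky silyl group is chosen to survive the organometallic, basic and hydride steps ahead and to fall with fluoride at the end.

Step 2
Reactants: 2 3,4-dimethoxy-5-[(triisopropylsilyl)oxy]benzaldehyde
Product: 3 {3,4-dimethoxy-5-[(triisopropylsilyl)oxy]phenyl}methanol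
Conditions: NaBH4, MeOH/THF, 0 °C
Reagents that add atoms: none
Why: Borohydride reduction of an aromatic aldehyde to the benzylic alcohol is chemoselective and should leave the aryl silyl ether untouched at 0 °C.

Step 3
Reactants: 4 4-bromo-2-methoxyphenol
Product: 5 4-bromo-2-iodo-6-methoxyphenol
Conditions: NIS, TsOH·H2O (10 mol%), MeCN, 0 °C to rt
Reagents that add atoms: N-iodosuccinimide, O=C1CCC(=O)N1I
Why: Electrophilic aromatic iodination should go ortho to the free hydroxyl, the strongest director, because its para position is blocked by bromine.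

Step 4
Reactants: 3 {3,4-dimethoxy-5-[(triisopropylsilyl)oxy]phenyl}methanol; 5 4-bromo-2-iodo-6-methoxyphenol
Product: 6 5-bromo-1-iodo-3-methoxy-2-({3,4-dimethoxy-5-[(triisopropylsilyl)oxy]benzyl}oxy)benzene
Conditions: PPh3, DIAD, THF, 0 °C to rt
Reagents that add atoms: none
Why: Mitsunobu etherification joins the acidic phenol to the primary benzylic alcohol under neutral conditions that spare the aryl silyl ether and both aryl halides.

Step 5
Reactants: 6 5-bromo-1-iodo-3-methoxy-2-({3,4-dimethoxy-5-[(triisopropylsilyl)oxy]benzyl}oxy)benzene; 7 dimethyl oxalate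
Product: 9 methyl 2-[5-bromo-3-methoxy-2-({3,4-dimethoxy-5-[(triisopropylsilyl)oxy]benzyl}oxy)phenyl]-2-oxoacetate, via arylmagnesium chloride 8 (not isolated)
Conditions: i-PrMgCl·LiCl, THF, −20 °C; then cannulated into (CO2Me)2 (3 equiv), THF, −78 to 0 °C; aq NH4Cl
Reagents that add atoms: none
Why: Iodine–magnesium exchange should be far faster at the C–I bond, which is assisted by the ortho alkoxy group, than at the C–Br bond, and inverse addition of the aryl Grignard reagent to excess dimethyl oxalate should stop at the α-keto ester (acyl substitution).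

Step 6
Reactants: 9 methyl 2-[5-bromo-3-methoxy-2-({3,4-dimethoxy-5-[(triisopropylsilyl)oxy]benzyl}oxy)phenyl]-2-oxoacetate
Product: 11 methyl 2-[5-bromo-3-methoxy-2-({3,4-dimethoxy-5-[(triisopropylsilyl)oxy]benzyl}oxy)phenyl]-2-diazoacetate, via tosylhydrazone 10 (not isolated)
Conditions: TsNHNH2, toluene, 80 °C; then DBU, CH2Cl2, 0 °C to rt
Reagents that add atoms: p-toluenesulfonohydrazide, Cc1ccc(cc1)S(=O)(=O)NN
Why: Condensation of the α-keto ester with tosylhydrazide followed by base-induced loss of p-toluenesulfinate (Bamford–Stevens-type elimination) is a standard entry to aryldiazoacetates and uses no acid or strong nucleophile.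

Step 7
Reactants: 11 methyl 2-[5-bromo-3-methoxy-2-({3,4-dimethoxy-5-[(triisopropylsilyl)oxy]benzyl}oxy)phenyl]-2-diazoacetate
Product: 12 methyl (2S,3R)-5-bromo-7-methoxy-2-{3,4-dimethoxy-5-[(triisopropylsilyl)oxy]phenyl}-2,3-dihydro-1-benzofuran-3-carboxylate (cis)
Conditions: Rh2(R-PTTL)4 (dirhodium tetrakis[N-phthaloyl-(R)-tert-leucinate], 1 mol%), toluene, −78 to −60 °C
Reagents that add atoms: none
Why: The dirhodium carboxylate expels N2 from 11 to give an electrophilic donor/acceptor rhodium carbene at the future C3, which should insert into the O1–CH2–ring B C–H bond by a concerted, asynchronous hydride shift and C–C bond formation through a five-membered transition state. The closest known reaction type is the enantioselective intramolecular 1,5 C–H insertion of 2-(benzyloxy)aryl diazoacetates catalysed by N-phthaloyl amino acid dirhodium complexes, which gives cis-2-aryl-2,3-dihydrobenzofuran-3-carboxylates. The dihydrofuran ring (O1–C2–C3–C3a–C7a) closes by formation of the C2–C3 bond between the carbene carbon and the ether carbon held five atoms away (1,5-insertion, five-membered ring). C2 is set by the chiral carboxylate ligands, which distinguish the two enantiotopic hydrogens of the CH2 group (R-ligand for 2S), and C3 is set in the same event, the ester and ring B coming out cis under kinetic control. The step needs site selectivity for this C–H bond over aromatic cycloaddition and oxonium ylide formation, which is secured by geometry (it is the only C–H bond that can reach the carbene through a five-membered array) and by activation of the bond by O1 and the para-methoxy group of ring B. The aryl bromide, the methyl ethers and the silyl ether should be inert to the carbene at this temperature.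

Step 8
Reactants: 12 methyl (2S,3R)-5-bromo-7-methoxy-2-{3,4-dimethoxy-5-[(triisopropylsilyl)oxy]phenyl}-2,3-dihydro-1-benzofuran-3-carboxylate
Product: 13 methyl (2S,3S)-5-bromo-7-methoxy-2-{3,4-dimethoxy-5-[(triisopropylsilyl)oxy]phenyl}-2,3-dihydro-1-benzofuran-3-carboxylate (trans)
Conditions: DBU, toluene, rt
Reagents that add atoms: none
Why: Reversible deprotonation of the acidic C3–H next to the ester (base epimerisation) should equilibrate C3 to the more stable trans ester, while C2 is untouched because ring opening would need a disfavoured 5-endo retro-oxa-Michael path.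

Step 9
Reactants: 13 methyl (2S,3S)-5-bromo-7-methoxy-2-{3,4-dimethoxy-5-[(triisopropylsilyl)oxy]phenyl}-2,3-dihydro-1-benzofuran-3-carboxylate
Product: 14 [(2S,3R)-5-bromo-7-methoxy-2-{3,4-dimethoxy-5-[(triisopropylsilyl)oxy]phenyl}-2,3-dihydro-1-benzofuran-3-yl]methanol
Conditions: i-Bu2AlH, CH2Cl2, −78 to 0 °C; aq potassium sodium tartrate
Reagents that add atoms: none
Why: Aluminium hydride reduction of the ester to the primary alcohol at low temperature should not touch the aryl bromide or the silyl ether and does not epimerise C3 (the descriptor changes to 3R only by priority).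

Step 10
Reactants: 14 [(2S,3R)-5-bromo-7-methoxy-2-{3,4-dimethoxy-5-[(triisopropylsilyl)oxy]phenyl}-2,3-dihydro-1-benzofuran-3-yl]methanol
Product: 15 [(2S,3R)-5-bromo-7-methoxy-2-{3,4-dimethoxy-5-[(triisopropylsilyl)oxy]phenyl}-2,3-dihydro-1-benzofuran-3-yl]methyl 4-methylbenzenesulfonate
Conditions: TsCl, Et3N, DMAP (5 mol%), CH2Cl2, 0 °C to rt
Reagents that add atoms: p-toluenesulfonyl chloride, Cc1ccc(cc1)S(Cl)(=O)=O
Why: Sulfonylation of the unhindered primary alcohol turns it into a leaving group without involving either stereocentre.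

Step 11
Reactants: 15 [(2S,3R)-5-bromo-7-methoxy-2-{3,4-dimethoxy-5-[(triisopropylsilyl)oxy]phenyl}-2,3-dihydro-1-benzofuran-3-yl]methyl 4-methylbenzenesulfonate
Product: 16 (2S,3S)-5-bromo-7-methoxy-3-methyl-2-{3,4-dimethoxy-5-[(triisopropylsilyl)oxy]phenyl}-2,3-dihydro-1-benzofuran
Conditions: LiEt3BH, THF, 0 °C to rt
Reagents that add atoms: none
Why: SN2 displacement of the primary tosylate by the borohydride should give the C3 methyl group, the aryl bromide and silyl ether being inert to this hydride at 0 °C.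

Step 12
Reactants: 17 ethyl (2S)-2-hydroxypropanoate (ethyl (S)-lactate)
Product: 18 ethyl (2S)-2-[(tert-butyldimethylsilyl)oxy]propanoate
Conditions: TBSCl, imidazole, DMF, rt
Reagents that add atoms: tert-butyldimethylsilyl chloride, CC(C)(C)[Si](C)(C)Cl
Why: Imidazole-mediated silylation of the secondary alcohol does not touch the stereocentre and gives an ether stable to the organometallic steps.

Step 13
Reactants: 18 ethyl (2S)-2-[(tert-butyldimethylsilyl)oxy]propanoate
Product: 19 (2S)-2-[(tert-butyldimethylsilyl)oxy]-N-methoxy-N-methylpropanamide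
Conditions: MeNH(OMe)·HCl, i-PrMgCl, THF, −20 to 0 °C
Reagents that add atoms: N,O-dimethylhydroxylamine hydrochloride, CNOC.Cl
Why: The chloromagnesium amide of N,O-dimethylhydroxylamine converts the ester directly to the Weinreb amide (aminolysis) at low temperature, where α-silyloxy esters keep their configuration.

Step 14
Reactants: 16 (2S,3S)-5-bromo-7-methoxy-3-methyl-2-{3,4-dimethoxy-5-[(triisopropylsilyl)oxy]phenyl}-2,3-dihydro-1-benzofuran; 19 (2S)-2-[(tert-butyldimethylsilyl)oxy]-N-methoxy-N-methylpropanamide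
Product: 21 (2S)-2-[(tert-butyldimethylsilyl)oxy]-1-[(2S,3S)-7-methoxy-3-methyl-2-{3,4-dimethoxy-5-[(triisopropylsilyl)oxy]phenyl}-2,3-dihydro-1-benzofuran-5-yl]propan-1-one, via aryllithium 20 (not isolated)
Conditions: t-BuLi (2 equiv), THF, −78 °C; then 19, −78 to −40 °C; aq NH4Cl
Reagents that add atoms: none
Why: Bromine–lithium exchange at −78 °C should outrun any deprotonation, and the aryllithium adds once to the Weinreb amide to give a chelated tetrahedral adduct that releases the ketone only on work-up (Weinreb ketone synthesis), so the lactate stereocentre is carried over unchanged.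

Step 15
Reactants: 21 (2S)-2-[(tert-butyldimethylsilyl)oxy]-1-[(2S,3S)-7-methoxy-3-methyl-2-{3,4-dimethoxy-5-[(triisopropylsilyl)oxy]phenyl}-2,3-dihydro-1-benzofuran-5-yl]propan-1-one
Product: 22 (2S)-2-hydroxy-1-[(2S,3S)-2-(3-hydroxy-4,5-dimethoxyphenyl)-7-methoxy-3-methyl-2,3-dihydro-1-benzofuran-5-yl]propan-1-one
Conditions: Bu4NF, AcOH, THF, 0 °C to rt
Reagents that add atoms: none
Why: Fluoride buffered with acetic acid should cleave both the secondary and the aryl silyl ether (fluoride desilylation) while keeping the medium non-basic, which protects the α-hydroxy ketone from enolisation and α-ketol isomerisation.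

Step 16
Reactants: 22 (2S)-2-hydroxy-1-[(2S,3S)-2-(3-hydroxy-4,5-dimethoxyphenyl)-7-methoxy-3-methyl-2,3-dihydro-1-benzofuran-5-yl]propan-1-one
Product: 23 (1R,2S)-1-[(2S,3S)-2-(3-hydroxy-4,5-dimethoxyphenyl)-7-methoxy-3-methyl-2,3-dihydro-1-benzofuran-5-yl]propane-1,2-diol (CNP0229216.1)
Conditions: Zn(BH4)2 (from ZnCl2 and NaBH4 in Et2O), Et2O/THF, −30 to 0 °C; aq NH4Cl
Reagents that add atoms: none
Why: Zinc should tie the carbonyl oxygen and the α-hydroxyl into a five-membered chelate (Cram chelate model) so that hydride arrives from the face bearing the C2' hydrogen, opposite the C3' methyl, which gives the anti (erythro) diol and hence 1'R next to the fixed 2'S centre.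

**Compound list**

1 | 3-hydroxy-4,5-dimethoxybenzaldehyde | COc1cc(C=O)cc(O)c1OC | starting material
2 | 3,4-dimethoxy-5-[(triisopropylsilyl)oxy]benzaldehyde | COc1cc(C=O)cc(O[Si](C(C)C)(C(C)C)C(C)C)c1OC | intermediate
3 | {3,4-dimethoxy-5-[(triisopropylsilyl)oxy]phenyl}methanol | COc1cc(CO)cc(O[Si](C(C)C)(C(C)C)C(C)C)c1OC | intermediate
4 | 4-bromo-2-methoxyphenol | COc1cc(Br)ccc1O | starting material
5 | 4-bromo-2-iodo-6-methoxyphenol | COc1cc(Br)cc(I)c1O | intermediate
6 | 5-bromo-1-iodo-3-methoxy-2-({3,4-dimethoxy-5-[(triisopropylsilyl)oxy]benzyl}oxy)benzene | COc1cc(Br)cc(I)c1OCc1cc(OC)c(OC)c(O[Si](C(C)C)(C(C)C)C(C)C)c1 | intermediate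
7 | dimethyl oxalate | COC(=O)C(=O)OC | starting material
8 | [5-bromo-3-methoxy-2-({3,4-dimethoxy-5-[(triisopropylsilyl)oxy]benzyl}oxy)phenyl]magnesium chloride (not isolated) | COc1cc(Br)cc([Mg]Cl)c1OCc1cc(OC)c(OC)c(O[Si](C(C)C)(C(C)C)C(C)C)c1 | intermediate
9 | methyl 2-[5-bromo-3-methoxy-2-({3,4-dimethoxy-5-[(triisopropylsilyl)oxy]benzyl}oxy)phenyl]-2-oxoacetate | COC(=O)C(=O)c1cc(Br)cc(OC)c1OCc1cc(OC)c(OC)c(O[Si](C(C)C)(C(C)C)C(C)C)c1 | intermediate
10 | methyl 2-[5-bromo-3-methoxy-2-({3,4-dimethoxy-5-[(triisopropylsilyl)oxy]benzyl}oxy)phenyl]-2-[2-(4-methylbenzenesulfonyl)hydrazinylidene]acetate (E/Z mixture, not isolated) | COC(=O)C(=NNS(=O)(=O)c1ccc(C)cc1)c1cc(Br)cc(OC)c1OCc1cc(OC)c(OC)c(O[Si](C(C)C)(C(C)C)C(C)C)c1 | intermediate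
11 | methyl 2-[5-bromo-3-methoxy-2-({3,4-dimethoxy-5-[(triisopropylsilyl)oxy]benzyl}oxy)phenyl]-2-diazoacetate | COC(=O)C(=[N+]=[N-])c1cc(Br)cc(OC)c1OCc1cc(OC)c(OC)c(O[Si](C(C)C)(C(C)C)C(C)C)c1 | intermediate
12 | methyl (2S,3R)-5-bromo-7-methoxy-2-{3,4-dimethoxy-5-[(triisopropylsilyl)oxy]phenyl}-2,3-dihydro-1-benzofuran-3-carboxylate (cis) | COc1cc([C@H]2Oc3c(OC)cc(Br)cc3[C@H]2C(=O)OC)cc(O[Si](C(C)C)(C(C)C)C(C)C)c1OC | intermediate
13 | methyl (2S,3S)-5-bromo-7-methoxy-2-{3,4-dimethoxy-5-[(triisopropylsilyl)oxy]phenyl}-2,3-dihydro-1-benzofuran-3-carboxylate (trans) | COc1cc([C@H]2Oc3c(OC)cc(Br)cc3[C@@H]2C(=O)OC)cc(O[Si](C(C)C)(C(C)C)C(C)C)c1OC | intermediate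
14 | [(2S,3R)-5-bromo-7-methoxy-2-{3,4-dimethoxy-5-[(triisopropylsilyl)oxy]phenyl}-2,3-dihydro-1-benzofuran-3-yl]methanol | COc1cc([C@H]2Oc3c(OC)cc(Br)cc3[C@@H]2CO)cc(O[Si](C(C)C)(C(C)C)C(C)C)c1OC | intermediate
15 | [(2S,3R)-5-bromo-7-methoxy-2-{3,4-dimethoxy-5-[(triisopropylsilyl)oxy]phenyl}-2,3-dihydro-1-benzofuran-3-yl]methyl 4-methylbenzenesulfonate | COc1cc([C@H]2Oc3c(OC)cc(Br)cc3[C@@H]2COS(=O)(=O)c4ccc(C)cc4)cc(O[Si](C(C)C)(C(C)C)C(C)C)c1OC | intermediate
16 | (2S,3S)-5-bromo-7-methoxy-3-methyl-2-{3,4-dimethoxy-5-[(triisopropylsilyl)oxy]phenyl}-2,3-dihydro-1-benzofuran | COc1cc([C@H]2Oc3c(OC)cc(Br)cc3[C@@H]2C)cc(O[Si](C(C)C)(C(C)C)C(C)C)c1OC | intermediate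
17 | ethyl (2S)-2-hydroxypropanoate | C[C@H](O)C(=O)OCC | starting material
18 | ethyl (2S)-2-[(tert-butyldimethylsilyl)oxy]propanoate | C[C@H](O[Si](C)(C)C(C)(C)C)C(=O)OCC | intermediate
19 | (2S)-2-[(tert-butyldimethylsilyl)oxy]-N-methoxy-N-methylpropanamide | C[C@H](O[Si](C)(C)C(C)(C)C)C(=O)N(C)OC | intermediate
20 | [(2S,3S)-7-methoxy-3-methyl-2-{3,4-dimethoxy-5-[(triisopropylsilyl)oxy]phenyl}-2,3-dihydro-1-benzofuran-5-yl]lithium (not isolated) | COc1cc([C@H]2Oc3c(OC)cc([Li])cc3[C@@H]2C)cc(O[Si](C(C)C)(C(C)C)C(C)C)c1OC | intermediate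
21 | (2S)-2-[(tert-butyldimethylsilyl)oxy]-1-[(2S,3S)-7-methoxy-3-methyl-2-{3,4-dimethoxy-5-[(triisopropylsilyl)oxy]phenyl}-2,3-dihydro-1-benzofuran-5-yl]propan-1-one | COc1cc([C@H]2Oc3c(OC)cc(C(=O)[C@H](C)O[Si](C)(C)C(C)(C)C)cc3[C@@H]2C)cc(O[Si](C(C)C)(C(C)C)C(C)C)c1OC | intermediate
22 | (2S)-2-hydroxy-1-[(2S,3S)-2-(3-hydroxy-4,5-dimethoxyphenyl)-7-methoxy-3-methyl-2,3-dihydro-1-benzofuran-5-yl]propan-1-one | COc1cc([C@H]2Oc3c(OC)cc(C(=O)[C@H](C)O)cc3[C@@H]2C)cc(O)c1OC | intermediate
23 | (1R,2S)-1-[(2S,3S)-2-(3-hydroxy-4,5-dimethoxyphenyl)-7-methoxy-3-methyl-2,3-dihydro-1-benzofuran-5-yl]propane-1,2-diol | COc1cc([C@H]2Oc3c(OC)cc([C@@H](O)[C@H](C)O)cc3[C@@H]2C)cc(O)c1OC | target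

**Step count**

Total: 16 steps. Longest linear sequence: 13 steps (1 → 2 → 3 → 6 → 9 → 11 → 12 → 13 → 14 → 15 → 16 → 21 → 22 → 23).

**Steps most likely to fail**

Step 7. The chiral pocket may discriminate poorly between the two enantiotopic ether hydrogens, because the C7 methoxy group next to the benzyloxy oxygen changes how the ether arm folds toward the carbene. The result would be erosion of enantioselectivity. The fallback gives up catalyst control and sets out from 11. Insertion with achiral Rh2(OAc)4 in CH2Cl2 at rt should give the ester as a stereorandom mixture, methyl 5-bromo-7-methoxy-2-{3,4-dimethoxy-5-[(triisopropylsilyl)oxy]phenyl}-2,3-dihydro-1-benzofuran-3-carboxylate F1. Equilibration with DBU as in step 8 converts it to the racemic trans ester, that is 13 together with its mirror image, the (2R,3R)-trans ester F2. Preparative chromatography on a chiral stationary phase removes F2, and the route is rejoined at 13.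

Step 14. Proton transfer to the aryllithium (from C2–H or from the α-position of the amide) may compete with acyl substitution. This would cause loss of the metalated position and partial erosion of the lactate centre. The fallback replaces acyl substitution by carbonyl addition followed by oxidation, and sets out from 16 and 18. Ester 18 is reduced with i-Bu2AlH (CH2Cl2, −78 °C) to (2S)-2-[(tert-butyldimethylsilyl)oxy]propanal F3. The aryllithium 20, made from 16 as before, is added to F3 at −78 °C, where addition to the aldehyde is much faster than proton transfer. This gives (2S)-2-[(tert-butyldimethylsilyl)oxy]-1-[(2S,3S)-7-methoxy-3-methyl-2-{3,4-dimethoxy-5-[(triisopropylsilyl)oxy]phenyl}-2,3-dihydro-1-benzofuran-5-yl]propan-1-ol F4 as a mixture of C1' epimers. Dess–Martin periodinane (NaHCO3, CH2Cl2, rt) oxidises both epimers to the same ketone, and the route is rejoined at 21.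

Step 16. Facial selectivity may be poor if the zinc chelate is loose, since the free phenol and the ether oxygens compete for zinc and open the way to non-chelated hydride delivery. The fallback moves from substrate (chelate) control to catalyst control and sets out from 22. Asymmetric transfer hydrogenation with RuCl[(S,S)-TsDPEN](p-cymene) in HCO2H/Et3N at rt delivers hydride to the aryl ketone face fixed by the ligand. This ligand configuration corresponds to the 1'R carbinol, and anti-1,2-diols from 2-hydroxy-1-arylpropan-1-ones are a known outcome of this catalyst class. The product is 23 itself, so the route is rejoined at 23 and no new compound is made.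

**Further compounds**

F1 | step 7 | methyl 5-bromo-7-methoxy-2-{3,4-dimethoxy-5-[(triisopropylsilyl)oxy]phenyl}-2,3-dihydro-1-benzofuran-3-carboxylate (mixture of stereoisomers) | COC(=O)C1C(Oc2c(OC)cc(Br)cc12)c1cc(OC)c(OC)c(O[Si](C(C)C)(C(C)C)C(C)C)c1
F2 | step 7 | methyl (2R,3R)-5-bromo-7-methoxy-2-{3,4-dimethoxy-5-[(triisopropylsilyl)oxy]phenyl}-2,3-dihydro-1-benzofuran-3-carboxylate | COc1cc([C@@H]2Oc3c(OC)cc(Br)cc3[C@H]2C(=O)OC)cc(O[Si](C(C)C)(C(C)C)C(C)C)c1OC
F3 | step 14 | (2S)-2-[(tert-butyldimethylsilyl)oxy]propanal | C[C@H](O[Si](C)(C)C(C)(C)C)C=O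
F4 | step 14 | (2S)-2-[(tert-butyldimethylsilyl)oxy]-1-[(2S,3S)-7-methoxy-3-methyl-2-{3,4-dimethoxy-5-[(triisopropylsilyl)oxy]phenyl}-2,3-dihydro-1-benzofuran-5-yl]propan-1-ol (C1 epimers) | COc1cc([C@H]2Oc3c(OC)cc(C(O)[C@H](C)O[Si](C)(C)C(C)(C)C)cc3[C@@H]2C)cc(O[Si](C(C)C)(C(C)C)C(C)C)c1OC
F0 | step 16 | none | none
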